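The carbocycle is read as a dearomatised benzene: ring carbons C1–C6 are the ring of ethyl benzoate 1, C7 is its carboxyl carbon, and the cis C2–O/C3–O pair is an ortho,meta cis-dihydrodiol. Everything rests on one whole-cell toluene dioxygenase oxidation, which adds both atoms of O2 (2) to C2 and C3 of the flat, achiral arene from one face and gives the (5S,6R) diene diol ester 3 as one enantiomer. Ester reduction, benzoylation of C7–OH and then C3–OH, and an epoxidation of C1=C6 directed by the free C2 hydroxyl then build the all-cis oxirane/hydroxyl/benzoate array, with C4=C5 left over from the diene.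

Key step: step 1

Remark: atoms are numbered as in 7-oxabicyclo[4.1.0]hept-4-ene (C1 quaternary oxirane carbon carrying C7H2, C2 carbinol, C3 benzoyloxy carbon, C4=C5, C6 oxirane CH, O7); the SMILES is read as having O7, C2–OH and C3–OBz on one ring face, and the recombinant dioxygenase strain is assumed to be at hand as a biocatalyst.

Step 1
Reactants: 1 ethyl benzoate; 2 dioxygen (from air)
Product: 3 ethyl (5S,6R)-5,6-dihydroxycyclohexa-1,3-diene-1-carboxylate
Conditions: E. coli JM109 (pDTG601) whole cells expressing toluene dioxygenase, IPTG induction, glucose-fed defined medium, air sparge, pH 7, 30–35 °C, slow feed of 1; centrifugation, EtOAc extraction at pH 7–8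
Reagents that add atoms: dioxygen, O=O
Why: A three-component non-heme iron dioxygenase (reductase, ferredoxin, oxygenase) in the cells passes two electrons from NADH to its iron site, where O2 is activated and both of its atoms are handed to one face of bound 1 at the ring carbons ortho and meta to the ester, so the future C2–O and C3–O bonds form in a single suprafacial event and the benzene ring becomes a cyclohexa-1,3-diene. The closest known reaction type is the whole-cell toluene dioxygenase cis-dihydroxylation of monosubstituted benzenes, for which benzoate esters are accepted substrates. No ring is closed; the carbocycle of the target is the former arene ring. Both new stereocentres, C5 (S) and C6 (R) of 3 (later C3 and C2), are dictated by the chiral active site, which exposes only one enantiotopic face of the flat substrate to the iron-bound oxygen. The step needs ortho,meta regioselectivity and a single face, and both are secured by the lone ester substituent, which docks the ring in one orientation in the binding pocket. The host lacks the diol dehydrogenase, so 3 accumulates, and the conjugated ester slows its dehydration to a phenol during neutral isolation.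

Step 2
Reactants: 3 ethyl (5S,6R)-5,6-dihydroxycyclohexa-1,3-diene-1-carboxylate
Product: 5 (1S,2R)-3-(hydroxymethyl)cyclohexa-3,5-diene-1,2-diol, via dienal 4 (not isolated)
Conditions: i-Bu2AlH (5 equiv), THF, −78 to −20 °C; MeOH quench, aq. KNaC4H4O6 (potassium sodium tartrate), NaCl-saturated EtOAc extraction at pH 7–8, base-washed glassware
Reagents that add atoms: none
Why: Ester-to-allylic-alcohol reduction with diisobutylaluminium hydride, which adds hydride 1,2 to the conjugated ester by way of the aldehyde while the first two equivalents hold the ring hydroxyls as aluminium alkoxides; no stereocentre is touched, and the acid-free work-up should keep the diene diol from dehydrating.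

Step 3
Reactants: 5 (1S,2R)-3-(hydroxymethyl)cyclohexa-3,5-diene-1,2-diol; 6 benzoyl chloride
Product: 7 [(5S,6R)-5,6-dihydroxycyclohexa-1,3-dien-1-yl]methyl benzoate
Conditions: BzCl (1.0 equiv), 2,4,6-collidine, CH2Cl2/THF, −78 to −40 °C
Reagents that add atoms: benzoyl chloride, O=C(Cl)c1ccccc1
Why: Chemoselective esterification with an acid chloride and a hindered pyridine base at low temperature, in which the primary allylic C7 hydroxyl should react well ahead of the two secondary ring hydroxyls; no stereocentre is involved.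

Step 4
Reactants: 7 [(5S,6R)-5,6-dihydroxycyclohexa-1,3-dien-1-yl]methyl benzoate; 6 benzoyl chloride
Product: 8 (1S,6R)-5-[(benzoyloxy)methyl]-6-hydroxycyclohexa-2,4-dien-1-yl benzoate
Conditions: BzCl (1.1 equiv), Ph2BOCH2CH2NH2 (10 mol%), i-Pr2NEt, MeCN, 0 °C
Reagents that add atoms: benzoyl chloride, O=C(Cl)c1ccccc1
Why: Borinic-acid-catalysed regioselective monoacylation of a cis-1,2-diol, in which the diol is bound as a tetracoordinate borinate and benzoylated once at its more accessible oxygen, the distal C3 oxygen, because the C2 oxygen is flanked by the substituted ring carbon; no C–O bond is broken, so both stereocentres are kept.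

Step 5
Reactants: 8 (1S,6R)-5-[(benzoyloxy)methyl]-6-hydroxycyclohexa-2,4-dien-1-yl benzoate; 9 tert-butyl hydroperoxide
Product: 10 [(1S,2S,3S,6R)-3-(benzoyloxy)-2-hydroxy-7-oxabicyclo[4.1.0]hept-4-en-1-yl]methyl benzoate
Conditions: VO(acac)2 (5 mol%), t-BuOOH (1.3 equiv, in decane), CH2Cl2, 0 °C, dark; aq. Na2S2O3 wash
Reagents that add atoms: tert-butyl hydroperoxide, CC(C)(C)OO
Why: Vanadium-catalysed hydroxyl-directed epoxidation of an allylic alcohol, in which the free C2 hydroxyl binds pentavalent vanadium as an alkoxide next to the tert-butylperoxide ligand and oxygen passes intramolecularly to the adjacent trisubstituted C1=C6 bond on the face of that hydroxyl, setting C1 (S) and C6 (R) syn to C2–OH and C3–OBz, while C4=C5, whose allylic oxygen is esterified, is not addressed.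

Compound list
1 | ethyl benzoate | CCOC(=O)c1ccccc1 | starting material
2 | dioxygen | O=O | starting material
3 | ethyl (5S,6R)-5,6-dihydroxycyclohexa-1,3-diene-1-carboxylate | CCOC(=O)C1=CC=C[C@H](O)[C@@H]1O | intermediate
4 | (5S,6R)-5,6-dihydroxycyclohexa-1,3-diene-1-carbaldehyde (held in the flask as its aluminium alkoxide) | O=CC1=CC=C[C@H](O)[C@@H]1O | intermediate
5 | (1S,2R)-3-(hydroxymethyl)cyclohexa-3,5-diene-1,2-diol | OCC1=CC=C[C@H](O)[C@@H]1O | intermediate
6 | benzoyl chloride | O=C(Cl)c1ccccc1 | starting material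
7 | [(5S,6R)-5,6-dihydroxycyclohexa-1,3-dien-1-yl]methyl benzoate | O=C(OCC1=CC=C[C@H](O)[C@@H]1O)c1ccccc1 | intermediate
8 | (1S,6R)-5-[(benzoyloxy)methyl]-6-hydroxycyclohexa-2,4-dien-1-yl benzoate | O=C(OCC1=CC=C[C@H](OC(=O)c2ccccc2)[C@@H]1O)c1ccccc1 | intermediate
9 | tert-butyl hydroperoxide | CC(C)(C)OO | starting material
10 | [(1S,2S,3S,6R)-3-(benzoyloxy)-2-hydroxy-7-oxabicyclo[4.1.0]hept-4-en-1-yl]methyl benzoate | O=C(OC[C@@]12O[C@@H]1C=C[C@H](OC(=O)c1ccccc1)[C@@H]2O)c1ccccc1 | target

Total step count: 5. Longest linear sequence: 5 steps (1 to 10).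

Steps most likely to fail

Step 4. The two secondary hydroxyls of the cis-diol may not be told apart well enough, a third benzoyl group may be introduced, or the base may induce a 1,2-benzoyl shift between O3 and O2. The fallback replaces kinetic acylation selectivity by protecting-group differentiation and sets out from 7. Silylation of the less hindered distal hydroxyl (Et3SiCl, imidazole, DMF, −40 °C) should give [(5S,6R)-6-hydroxy-5-[(triethylsilyl)oxy]cyclohexa-1,3-dien-1-yl]methyl benzoate F4. The hindered hydroxyl is then capped (t-BuMe2SiOTf, 2,6-lutidine, CH2Cl2, −78 °C) to give [(5S,6R)-6-[(tert-butyldimethylsilyl)oxy]-5-[(triethylsilyl)oxy]cyclohexa-1,3-dien-1-yl]methyl benzoate F5. Buffered HF·pyridine (pyridine, THF, 0 °C) should remove only the more labile triethylsilyl group, giving [(5S,6R)-6-[(tert-butyldimethylsilyl)oxy]-5-hydroxycyclohexa-1,3-dien-1-yl]methyl benzoate F6. Benzoylation of the single free hydroxyl (BzCl, pyridine, DMAP, CH2Cl2, 0 °C) leads to (1S,6R)-5-[(benzoyloxy)methyl]-6-[(tert-butyldimethylsilyl)oxy]cyclohexa-2,4-dien-1-yl benzoate F7. Removal of the remaining silyl ether with HF·pyridine (THF, 0 °C to room temperature) brings the sequence back to the route at 8.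

Step 5. The vanadium Lewis acid may ionise the dienylic benzoate and trigger aromatisation, the C2 carbinol may be oxidised to a dienone instead of passing oxygen on, or C4=C5 may be attacked. The fallback moves the epoxidation ahead of the C3 benzoate, onto a diene with a poorer leaving group, and sets out from 7. Selective silylation of the distal hydroxyl (t-BuMe2SiCl, imidazole, DMF, −20 °C) should give [(5S,6R)-5-[(tert-butyldimethylsilyl)oxy]-6-hydroxycyclohexa-1,3-dien-1-yl]methyl benzoate F8. The same VO(acac)2/t-BuOOH epoxidation, directed by the free C2 hydroxyl, should give [(1S,2S,3S,6R)-3-[(tert-butyldimethylsilyl)oxy]-2-hydroxy-7-oxabicyclo[4.1.0]hept-4-en-1-yl]methyl benzoate F9. Desilylation with Bu4NF buffered by AcOH (THF, 0 °C) gives [(1S,2S,3S,6R)-2,3-dihydroxy-7-oxabicyclo[4.1.0]hept-4-en-1-yl]methyl benzoate F10. Its allylic C3 hydroxyl is benzoylated in preference to the C2 hydroxyl next to the fully substituted oxirane carbon (BzCl, 2,4,6-collidine, CH2Cl2, −40 °C), and the sequence comes back to the route at 10.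

Step 2. The unprotected diene diol passes through an aluminium-rich and then an aqueous medium; dehydration to phenolic material, Diels–Alder dimerisation on concentration and loss of the very polar triol to the water phase may erode the step. The fallback masks the diol and sets out from 3. Silylation of both hydroxyls (Et3SiCl, imidazole, DMF, 0 °C) should give ethyl (5S,6R)-5,6-bis[(triethylsilyl)oxy]cyclohexa-1,3-diene-1-carboxylate F1. Reduction with i-Bu2AlH (2.2 equiv, CH2Cl2, −78 °C) should give the lipophilic [(5S,6R)-5,6-bis[(triethylsilyl)oxy]cyclohexa-1,3-dien-1-yl]methanol F2. Benzoylation (BzCl, pyridine, CH2Cl2, 0 °C) gives [(5S,6R)-5,6-bis[(triethylsilyl)oxy]cyclohexa-1,3-dien-1-yl]methyl benzoate F3. Buffered HF·pyridine (pyridine, THF, 0 °C) then removes both silyl groups, and the sequence comes back to the route at 7 without the free triol 5 ever being handled.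

Further compounds
F1 | step 2 | ethyl (5S,6R)-5,6-bis[(triethylsilyl)oxy]cyclohexa-1,3-diene-1-carboxylate | CCOC(=O)C1=CC=C[C@H](O[Si](CC)(CC)CC)[C@@H]1O[Si](CC)(CC)CC
F2 | step 2 | [(5S,6R)-5,6-bis[(triethylsilyl)oxy]cyclohexa-1,3-dien-1-yl]methanol | OCC1=CC=C[C@H](O[Si](CC)(CC)CC)[C@@H]1O[Si](CC)(CC)CC
F3 | step 2 | [(5S,6R)-5,6-bis[(triethylsilyl)oxy]cyclohexa-1,3-dien-1-yl]methyl benzoate | O=C(OCC1=CC=C[C@H](O[Si](CC)(CC)CC)[C@@H]1O[Si](CC)(CC)CC)c1ccccc1
F4 | step 4 | [(5S,6R)-6-hydroxy-5-[(triethylsilyl)oxy]cyclohexa-1,3-dien-1-yl]methyl benzoate | O=C(OCC1=CC=C[C@H](O[Si](CC)(CC)CC)[C@@H]1O)c1ccccc1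
F5 | step 4 | [(5S,6R)-6-[(tert-butyldimethylsilyl)oxy]-5-[(triethylsilyl)oxy]cyclohexa-1,3-dien-1-yl]methyl benzoate | O=C(OCC1=CC=C[C@H](O[Si](CC)(CC)CC)[C@@H]1O[Si](C)(C)C(C)(C)C)c1ccccc1
F6 | step 4 | [(5S,6R)-6-[(tert-butyldimethylsilyl)oxy]-5-hydroxycyclohexa-1,3-dien-1-yl]methyl benzoate | O=C(OCC1=CC=C[C@H](O)[C@@H]1O[Si](C)(C)C(C)(C)C)c1ccccc1
F7 | step 4 | (1S,6R)-5-[(benzoyloxy)methyl]-6-[(tert-butyldimethylsilyl)oxy]cyclohexa-2,4-dien-1-yl benzoate | O=C(OCC1=CC=C[C@H](OC(=O)c2ccccc2)[C@@H]1O[Si](C)(C)C(C)(C)C)c1ccccc1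
F8 | step 5 | [(5S,6R)-5-[(tert-butyldimethylsilyl)oxy]-6-hydroxycyclohexa-1,3-dien-1-yl]methyl benzoate | O=C(OCC1=CC=C[C@H](O[Si](C)(C)C(C)(C)C)[C@@H]1O)c1ccccc1
F9 | step 5 | [(1S,2S,3S,6R)-3-[(tert-butyldimethylsilyl)oxy]-2-hydroxy-7-oxabicyclo[4.1.0]hept-4-en-1-yl]methyl benzoate | O=C(OC[C@@]12O[C@@H]1C=C[C@H](O[Si](C)(C)C(C)(C)C)[C@@H]2O)c1ccccc1
F10 | step 5 | [(1S,2S,3S,6R)-2,3-dihydroxy-7-oxabicyclo[4.1.0]hept-4-en-1-yl]methyl benzoate | O=C(OC[C@@]12O[C@@H]1C=C[C@H](O)[C@@H]2O)c1ccccc1
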